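## The problem

Numbering used throughout: C12 is the oxygenated methylene on C1; the chain runs C1 (quaternary, methyl) – C2 – C3 – C4 (ketone) – C5=C6 (methyl on C6) – C7 – C8 (methyl) – C9 – C10 – C11, with ring bonds C2–C7, C3–C8 and C1–C11.

The target 22 is the tris-angelate of a C15 enone-triol in which three carbocycles share one cyclobutane: ring A (cyclohexenone C2–C3–C4–C5–C6–C7), ring B (seven-membered, C1–C2–C7–C8–C9–C10–C11) and ring C (C2–C3–C8–C7). Ring A with ring C is a bicyclo[3.1.1]heptenone, and ring B bridges the other two corners of ring C. There are seven stereocentres: the quaternary C1 and C8, the ring C methines C2, C3 and C7, and the carbinol carbons C9 and C11. On ring B the C1 methyl, H2, H7, the C8 methyl and the C11 oxygen lie on one face; C12, C3, C6 and the C9 oxygen lie on the other. C2, C3, C7 and C8 are interlocked: once ring A and ring B are cis-fused at C2–C7, closing C3–C8 can give only one configuration at the two new centres. C1 must be set against C2, C11–O must end up syn to the C1 methyl, and C9–O anti to C11–O, so C1 can steer C11 and C11 can steer C9. The angelates are Michael acceptors and isomerise to tiglates under basic, nucleophilic or strongly acidic conditions. The cyclobutane lies between the C4 and C9 carbons and would be opened by electron-transfer reductants at the diketone stage. C7 can epimerise whenever it is α or γ to a carbonyl in a precursor. The feature that invites a direct closure of ring C is that C3 and C8 are the α carbons of the C4 ketone and of a C9 carbonyl, so C3–C8 is the central bond of a 1,4-diketone, and in a cis-fused ring A/ring B bicycle the two carbons sit gauche across C2–C7. If ring B carries a C10=C11 double bond in place of the C11 oxygen, each ketone is an enone with exactly one enolisable α′ position (C3H2 and C8H), because C5, C10 and C11 are sp2 and C1 is quaternary.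

## Retrosynthesis

**Esters last.** The three acyl C–O bonds of 22 are cut first, giving triol 19 and three molecules of angelic acid 20, one for each hydroxyl. Carrying angelates earlier is excluded: they would not survive the amide base of the ring C closure, the boryl–copper reagent or fluoride. The forward step must acylate one neopentyl primary and two hindered secondary hydroxyls without Z to E isomerisation.

**C9 and C11 oxygens.** Triol 19 comes from silyl ether 18. The C9–O bond of 18 is traced to the C9 ketone of β-hydroxy ketone 17, reduced under direction of the C11 hydroxyl (1,3-anti). The C11–O bond of 17 is traced to the C10=C11 enone of tricycle 15 by conjugate borylation and oxidation. Placing the C11 oxygen after ring C closure, not before it, is deliberate: a C11 silyloxy group would leave C10 as a second enolisable methylene, invite β-elimination and make the double enolisation ambiguous. The tricycle 15 has the whole carbon skeleton, five stereocentres and no carbinol centres; the forward steps need face selectivity at C11 (anti to the large silyloxymethyl on C1) and intramolecular hydride delivery at C9.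

**Ring C (key cut).** The C3–C8 bond of 15 is cut to give the cis-fused bicyclic bis-enone 13, through its bis(silyl dienol ether) 14. Among the four cyclobutane bonds this is the only one flanked by two carbonyl α carbons, so it is the only one that an oxidative union of two enol derivatives can make. Cutting C2–C7 or C1–C2 instead would leave ring A or ring B still to be built across the four-membered ring. Bis-enone 13 is strain-free and has three relevant stereocentres (C1, C2, C7); C8 is enolised and need not be controlled. The forward reaction must enolise only at C3 and C8, oxidise at one electron per enol ether and close a four-membered ring.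

**C12 oxidation level and protecting groups.** Bis-enone 13 is traced through silyl enol ether 12, alcohol 11 and diol 10 to keto ester 9. C12 is a methyl ester while ring A is built, because a small, planar group is wanted there, and a tert-butyldiphenylsilyloxymethyl group afterwards, because a large group is wanted for the C11 oxygenation. The exchange is made while ring A is still masked as its silyl enol ether, so only the ring B ketone has to be reduced and re-oxidised.

**Ring B size.** Keto ester 9 is cut at C7–C8 and C8–C9, removing the CH(CH3) unit C8 and giving octalone 8. In a seven-membered ring with the C9 ketone, the C2=C7 bond would not be conjugated and could not act as a dienophile. In the six-membered forerunner it is an enone double bond, and the homologation then only has to choose between migration of sp3 C7 and vinyl C10.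

**Ring A.** Octalone 8 is cut at C2–C3 and C6–C7 into dienone ester 5 and silyloxydiene 7 (Diels–Alder). Alkylation or conjugate addition on a preformed cyclohexenone would put the C2 and C7 substituents trans; a cycloaddition gives the cis fusion by its suprafacial course. Dienone 5 is achiral with two enantiotopic enone halves, so one catalytic asymmetric step sets C1, C2 and C7 together. The forward step needs the diene on the ester face of C1 and selection of one enone half.

**Starting materials.** Dienone 5 comes from ester 4 by oxidation of the doubly allylic methylene, 4 from acid 3, and 3 from benzoic acid 1 by reductive methylation. Diene 7 comes from (E)-pent-3-en-2-one 6.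

## Roads not taken

**Alternative 1:** The cut is C1–C2, with ring C already present. In the forward step the magnesium enolate (Mg(ClO4)2, Et3N) of the β-keto ester chain of cyclobutene ester A1 adds through C1 to C2, closing ring B across the four-membered ring to give A2.
- Merits: the cyclobutane never has to be made by a strained closure; the Michael closure is mild, sets quaternary C1 and C2 in one event, and the C9 oxygen is in place beforehand.
- Weak points: a seven-membered closure onto a cyclobutene carbon next to quaternary C8; little bias for the enolate face that sets C1; ring A is still missing after A2. The ester carbon C4 and the ketal carbon C6 would have to be joined through C5 across the 1,3-positions of the cyclobutane, and the C12 ester reduced among other carbonyl groups.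
- Comparison: this road is better in that ring C formation is not at stake and C9 is set early. Against that, the chosen plan completes the skeleton in its key step from a bicycle made in few steps, has C3 and C8 dictated by the ring fusion and not by enolate-face selectivity, and needs no carboxyl-to-ring conversions afterwards.

**Alternative 2:** The cut removes C10 (bonds C9–C10 and C10–C11). In the forward step the C9=C11 silyl enol ether A3 is cyclopropanated with ZnEt2/CH2I2 and the siloxycyclopropane is opened with FeCl3, then NaOAc, enlarging the six-membered bridge to the cycloheptenone A4.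
- Merits: the expansion is well precedented; the enol ether can form on one side only because C8 is quaternary; A4 is compound 15 with a tert-butyldimethylsilyl in place of the tert-butyldiphenylsilyl group, so the endgame would be steps 12–15 of the chosen route.
- Weak points: A3 is a doubly bridged tricycle more strained than the target, and its preparation still needs a cyclobutane-forming step, so the hard problem is moved, not removed; the FeCl3 opening passes through radicals next to the strained ring and an enone.
- Comparison: from A4 onward the two roads are equal, and the key step of this one rests on firmer precedent than a four-membered oxidative closure. The chosen plan reaches the same bis-enone by making ring C directly from a strain-free bicycle, and puts its own one-carbon homologation on a simple octalone (step 6) where only alkyl versus vinyl migration has to be decided.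

**Alternative 3:** The cut is C2–C7. In the forward step the NH-pyrrolidine A5 reacts with PhI(OAc)2 and ammonium carbamate to give a 1,1-diazene; loss of N2 and collapse of the 1,4-biradical give the cyclobutane triester A6.
- Merits: A5 is the kind of pyrrolidine that a [3+2] cycloaddition delivers with good relative control; the contraction is stereoretentive; all four ring C substituents are in place.
- Weak points: the biradical is flanked by ester groups and a quaternary centre, so fragmentation to two alkenes competes with recombination. Afterwards both ring A and ring B must be built from ester termini across the 1,3-positions of the cyclobutane, with C5 and C10 still missing and two methyl esters to be told apart.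
- Comparison: this road is superior in certainty about the configuration around ring C and does not depend on a 4-exo closure. The chosen plan has ring A and ring B in place before ring C is closed and needs four steps after the key step, whereas this road leaves more than half of the skeletal bonds for later.

Key step: step 11

Assumption: the (S)-configured catalyst of step 5 is taken to give the enantiomer of 8 shown; if the sense of induction is the reverse, the (R)-catalyst is used and nothing else changes.

Assumption: C6 (in 8–12) and C8 (in 9–13) are erased in steps 10 and 11; C6 is written as the endo adduct, and C8, the carbinol carbon C9 of 10 and C3 of F2 are carried as mixtures with their SMILES descriptors left open.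

Step 1
Reactants: 1 benzoic acid
Product: 3 1-methylcyclohexa-2,5-diene-1-carboxylic acid, via dilithium enediolate 2 (not isolated)
Conditions: Li, NH3(l)/THF, −78 °C; then MeI; aq. HCl
Reagents that add atoms: iodomethane, CI
Why: Birch reductive alkylation: reduction of the benzoate stops at the cross-conjugated enediolate, which is methylated at the carboxyl-bearing carbon; this carbon becomes C1 and is not yet stereogenic.

Step 2
Reactants: 3 1-methylcyclohexa-2,5-diene-1-carboxylic acid
Product: 4 methyl 1-methylcyclohexa-2,5-diene-1-carboxylate
Conditions: MeI, K2CO3, DMF, rt
Reagents that add atoms: iodomethane, CI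
Why: O-alkylation of the carboxylate (SN2); the ester is the small C12 group wanted for step 5.

Step 3
Reactants: 4 methyl 1-methylcyclohexa-2,5-diene-1-carboxylate
Product: 5 methyl 1-methyl-4-oxocyclohexa-2,5-diene-1-carboxylate
Conditions: CrO3 (10 mol%), t-BuOOH, CH2Cl2, rt
Reagents that add atoms: tert-butyl hydroperoxide, CC(C)(C)OO
Why: Chromium-catalysed oxidation of the doubly allylic methylene to the cross-conjugated dienone; the quaternary carbon blocks aromatisation. The product is achiral with two enantiotopic enone halves.

Step 4
Reactants: 6 (E)-pent-3-en-2-one
Product: 7 (E)-2-(triisopropylsilyloxy)penta-1,3-diene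
Conditions: i-Pr3SiOTf, Et3N, CH2Cl2, 0 °C
Reagents that add atoms: triisopropylsilyl trifluoromethanesulfonate, CC(C)[Si](OS(=O)(=O)C(F)(F)F)(C(C)C)C(C)C
Why: Soft enolisation: the O-silylated enone is deprotonated at its methyl group to give the 2-silyloxydiene, with the E double bond untouched.

Step 5
Reactants: 5 methyl 1-methyl-4-oxocyclohexa-2,5-diene-1-carboxylate, 7 (E)-2-(triisopropylsilyloxy)penta-1,3-diene
Product: 8 methyl 1,5-dimethyl-4-oxo-7-(triisopropylsilyloxy)-1,4,4a,5,8,8a-hexahydronaphthalene-1-carboxylate (cis-fused; C1/C2/C7 configured as in 22)
Conditions: (S)-3,3-diphenyl-1-(o-tolyl)tetrahydro-1H,3H-pyrrolo[1,2-c][1,3,2]oxazaborole·HN(SO2CF3)2 (20 mol%), CH2Cl2, −78 to −20 °C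
Reagents that add atoms: none
Why: Catalytic enantioselective Diels–Alder reaction of an oxazaborolidinium-activated cyclic enone with a 2-silyloxydiene, forming C2–C3 and C6–C7; the nucleophilic CH2 terminus of the diene bonds to the β-carbon C2, and the suprafacial addition makes H2 and H7 cis. The diene should add on the face of C1 that carries the planar, smaller ester and not the methyl group, which puts C12 syn to C3; the catalyst selects the enone half that offers this face unshielded, so C1, C2 and C7 are set together, the expected by-product being the C1-epimeric diastereomer and not the enantiomer. C6 (endo) is erased in step 10.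

Step 6
Reactants: 8 Diels–Alder adduct
Product: 9 ring-expanded keto ester (cis-fused ring A/ring B bicycle; C12 methyl ester; ring A as C4=C5 triisopropylsilyl enol ether; ring B C9 ketone with C10=C11 and C8–H(Me) as an epimer mixture)
Conditions: CH3CHN2 (Et2O solution), Sc(OTf)3 (10 mol%), CH2Cl2, −78 °C
Reagents that add atoms: diazoethane, CC=[N+]=[N-]
Why: Lewis-acid-catalysed diazoalkane homologation of a cycloalkanone (Tiffeneau–Demjanov type): the diazo carbon adds to the only free ketone and sp3 C7 migrates in preference to vinyl C10, with retention at C7, inserting C8 between C7 and C9. The enol ether keeps C4 out of the reaction, and the homologation moves C7 out of the epimerisable α position.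

Step 7
Reactants: 9 ring-expanded keto ester
Product: 10 diol (C12 primary alcohol; C9 allylic alcohol as an epimer mixture; ring A silyl enol ether intact)
Conditions: i-Bu2AlH, CH2Cl2, −78 to 0 °C; aq. KNaC4H4O6
Reagents that add atoms: none
Why: Hydride reduction of the ester to the primary alcohol and 1,2-reduction of the enone; the triisopropylsilyl enol ether is inert to i-Bu2AlH.

Step 8
Reactants: 10 diol
Product: 11 hydroxy enone (C12–OH; C9 ketone with C10=C11; ring A silyl enol ether)
Conditions: MnO2, CH2Cl2, rt
Reagents that add atoms: none
Why: MnO2 oxidises the allylic alcohol only, returning the ring B enone and leaving the neopentyl primary alcohol.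

Step 9
Reactants: 11 hydroxy enone
Product: 12 tert-butyldiphenylsilyl ether of 11
Conditions: t-BuPh2SiCl, imidazole, DMF, rt
Reagents that add atoms: tert-butyl(chloro)diphenylsilane, CC(C)(C)[Si](Cl)(c1ccccc1)c1ccccc1
Why: Silylation of the primary alcohol; the group is stable to amide base and to buffered (NH4)2Ce(NO3)6 and makes C12 the large substituent on C1 for step 12.

Step 10
Reactants: 12 silyl ether
Product: 13 cis-fused bicyclic bis-enone (ring A: C4 ketone, C5=C6 with C6 methyl, C3H2; ring B: C9 ketone, C10=C11, C8–H(Me) epimers; C12–OSi(t-Bu)Ph2)
Conditions: Pd(OAc)2 (1.1 equiv), MeCN, 40 °C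
Reagents that add atoms: none
Why: Saegusa–Ito oxidation: the C5-bound palladium enolate formed from the Diels–Alder-derived enol ether can only eliminate the C6 hydride, so the ring A enone appears as C5=C6 and the C6 stereocentre is erased.

Step 11
Reactants: 13 cis-fused bicyclic bis-enone
Product: 15 tricyclic bis-enone (rings A, B and C complete; C4 and C9 ketones; C5=C6 and C10=C11; C12–OSi(t-Bu)Ph2), via bis(trimethylsilyl dienol ether) 14 (not isolated)
Conditions: LiN(i-Pr)2, Me3SiCl, THF, −78 °C; pentane, filtration, evaporation; then (NH4)2Ce(NO3)6, NaHCO3, MeCN, −30 °C
Reagents that add atoms: none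
Why: Kinetic deprotonation with in situ silylation turns each enone into its cross-conjugated 2-silyloxydiene: C3 is the only α′ position of the C4 enone and C8 the only enolisable position of the C9 enone (C10 and C11 are sp2, C1 is quaternary), so 14 forms as one regioisomer. Tetravalent cerium removes one electron from the more electron-rich, fully substituted C8=C9 enol ether; the radical cation, with spin at C8, adds to C3 of the ring A dienol ether, and the resulting α-silyloxy allyl radical is oxidised at once to the oxocarbenium ion, after which both silyl groups are lost to leave the 1,4-diketone. The closest known reaction type is the intramolecular oxidative coupling of bis(silyl enol ethers) and of ketone or ester bis-enolates to 1,4-dicarbonyl compounds, which has delivered three- and four-membered rings from dienolates. Ring C closes 4-exo-trig, and this one bond turns the fused bicycle into both bridged bicycles of the skeleton. The configurations at C3 and C8 are imposed, not selected: the two carbons can bond only on the face of C2–C7 where the cis fusion holds them gauche, which places H3 and the C8 methyl as in 22. The step needs site-selective enolisation (secured by the substitution pattern), coupling in preference to dehydrogenation of the ring A cyclohexadiene (favoured by intramolecularity, low temperature and a heterogeneous buffer) and survival of the silyl ether.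

Step 12
Reactants: 15 tricyclic bis-enone
Product: 17 β-hydroxy ketone (C11–OH syn to the C1 methyl; C9 ketone; ring A enone intact), via C11 pinacol boronate 16 (not isolated)
Conditions: B2pin2, CuCl (10 mol%), NaOt-Bu (15 mol%), (2-Ph2PC6H4)2O (10 mol%), MeOH, THF, rt; then NaBO3·4H2O, THF/H2O, 0 °C
Reagents that add atoms: sodium perborate (supplies the C11 hydroxyl oxygen), [Na+].[Na+].O[B-]1(O)OO[B-](O)(O)OO1
Why: Copper-catalysed conjugate borylation followed by C–B oxidation with retention; the disubstituted ring B enone reacts in preference to the β,β-disubstituted, bridged ring A enone. The boryl–copper reagent approaches C11 anti to the silyloxymethyl group on C1, on the face of the C1 methyl, which sets C11; perborate avoids nucleophilic epoxidation of the remaining enone.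

Step 13
Reactants: 17 β-hydroxy ketone
Product: 18 1,3-anti diol (C9–OH anti to C11–OH; C12–OSi(t-Bu)Ph2; ring A enone)
Conditions: Me4NBH(OAc)3, MeCN/AcOH, −30 °C
Reagents that add atoms: none
Why: Evans–Saksena reduction: the C11 hydroxyl exchanges onto boron and delivers hydride intramolecularly to the C9 carbonyl from its own face, giving the anti diol; the ring A ketone has no directing hydroxyl and is not reduced by triacetoxyborohydride.

Step 14
Reactants: 18 1,3-anti diol
Product: 19 triol (C9, C11 and C12 hydroxyls; ring A enone)
Conditions: Bu4NF, AcOH, THF, rt
Reagents that add atoms: none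
Why: Fluoride cleavage of the silyl ether, buffered with acetic acid; C3–H is a bridgehead and cannot epimerise.

Step 15
Reactants: 19 triol, 20 angelic acid (three equivalents are incorporated)
Product: 22 CNP0266467.1 (tris-angelate of 19), via angelic 2,4,6-trichlorobenzoic anhydride 21 (not isolated)
Conditions: 20 (4.5 equiv), 2,4,6-Cl3C6H2COCl (4.5 equiv), Et3N (9 equiv), toluene, rt; then 19 (1 equiv), 80 °C
Reagents that add atoms: angelic acid (second and third equivalents), C/C=C(/C)C(=O)O.C/C=C(/C)C(=O)O
Why: Yamaguchi-type mixed anhydride acylation, carried out three times on the same molecule: each of the C9, C11 and C12 hydroxyls takes one angeloyl group from one molecule of 21, so three molecules of 20 end up in 22 and an excess of 21 is used to drive the two hindered secondary hydroxyls to completion. The alcohols attack the angeloyl carbonyl because the aroyl carbonyl is shielded by its two ortho chlorines, and omitting a nucleophilic catalyst suppresses Z to E isomerisation to the tiglate.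

Compound list

1 | benzoic acid | OC(=O)c1ccccc1 | starting material
2 | dilithium enediolate from Birch reduction of benzoate | [Li+].[Li+].[O-]C([O-])=C1C=CCC=C1 | intermediate (not isolated)
3 | 1-methylcyclohexa-2,5-diene-1-carboxylic acid | CC1(C=CCC=C1)C(=O)O | intermediate
4 | methyl 1-methylcyclohexa-2,5-diene-1-carboxylate | COC(=O)C1(C)C=CCC=C1 | intermediate
5 | methyl 1-methyl-4-oxocyclohexa-2,5-diene-1-carboxylate | COC(=O)C1(C)C=CC(=O)C=C1 | intermediate
6 | (E)-pent-3-en-2-one | C/C=C/C(C)=O | starting material
7 | (E)-2-(triisopropylsilyloxy)penta-1,3-diene | C/C=C/C(=C)O[Si](C(C)C)(C(C)C)C(C)C | intermediate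
8 | Diels–Alder adduct: cis-fused octalone, C12 methyl ester and methyl on C1, ring A as C4=C5 triisopropylsilyl enol ether, H2/H7/H6 cis, C12 syn to C3, C9 ketone with C10=C11 | COC(=O)[C@]1(C)[C@@H]2CC(O[Si](C(C)C)(C(C)C)C(C)C)=C[C@H](C)[C@@H]2C(=O)C=C1 | intermediate
9 | ring-expanded keto ester: as 8 with C8–H(Me) inserted between C7 and the C9 ketone (C8 epimers) | COC(=O)[C@]1(C)[C@@H]2CC(O[Si](C(C)C)(C(C)C)C(C)C)=C[C@H](C)[C@@H]2C(C)C(=O)C=C1 | intermediate
10 | diol: C12 primary alcohol, C9 allylic alcohol (epimers), ring A silyl enol ether | OC[C@]1(C)[C@@H]2CC(O[Si](C(C)C)(C(C)C)C(C)C)=C[C@H](C)[C@@H]2C(C)C(O)C=C1 | intermediate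
11 | hydroxy enone: C12–OH, C9 ketone with C10=C11, ring A silyl enol ether | OC[C@]1(C)[C@@H]2CC(O[Si](C(C)C)(C(C)C)C(C)C)=C[C@H](C)[C@@H]2C(C)C(=O)C=C1 | intermediate
12 | tert-butyldiphenylsilyl ether of 11 | CC(C)(C)[Si](c1ccccc1)(c1ccccc1)OC[C@]1(C)[C@@H]2CC(O[Si](C(C)C)(C(C)C)C(C)C)=C[C@H](C)[C@@H]2C(C)C(=O)C=C1 | intermediate
13 | cis-fused bicyclic 4,9-dione (bis-enone): ring A C4 ketone with C5=C6(Me), ring B C9 ketone with C10=C11, C8–H(Me) epimers, H2/H7 cis, C1 methyl syn to H2, C12–OSi(t-Bu)Ph2 syn to C3 | CC(C)(C)[Si](c1ccccc1)(c1ccccc1)OC[C@]1(C)[C@@H]2CC(=O)C=C(C)[C@@H]2C(C)C(=O)C=C1 | intermediate (key step precursor)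
14 | bis(trimethylsilyl dienol ether) of 13 (C3=C4–OSiMe3 and C8=C9–OSiMe3) | CC(C)(C)[Si](c1ccccc1)(c1ccccc1)OC[C@]1(C)[C@@H]2C=C(O[Si](C)(C)C)C=C(C)[C@@H]2C(C)=C(O[Si](C)(C)C)C=C1 | intermediate (not isolated)
15 | tricyclic 4,9-dione (bis-enone): rings A, B and C, C3–C8 bond formed, C8 methyl and C1 methyl on the face of H2/H7, C10=C11, C12–OSi(t-Bu)Ph2 | CC(C)(C)[Si](c1ccccc1)(c1ccccc1)OC[C@]1(C)[C@@H]2[C@H]3C(=O)C=C(C)[C@@H]2[C@@]3(C)C(=O)C=C1 | intermediate (key step product)
16 | C11 pinacol boronate of the C9 ketone (boron syn to the C1 methyl) | CC(C)(C)[Si](c1ccccc1)(c1ccccc1)OC[C@]1(C)[C@@H]2[C@H]3C(=O)C=C(C)[C@@H]2[C@@]3(C)C(=O)C[C@H]1B1OC(C)(C)C(C)(C)O1 | intermediate (not isolated)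
17 | β-hydroxy ketone: C11–OH syn to the C1 methyl, C9 ketone | CC(C)(C)[Si](c1ccccc1)(c1ccccc1)OC[C@]1(C)[C@@H]2[C@H]3C(=O)C=C(C)[C@@H]2[C@@]3(C)C(=O)C[C@H]1O | intermediate
18 | 1,3-anti diol: C9–OH anti to C11–OH, C12 silyl ether | CC(C)(C)[Si](c1ccccc1)(c1ccccc1)OC[C@]1(C)[C@@H]2[C@H]3C(=O)C=C(C)[C@@H]2[C@@]3(C)[C@H](O)C[C@H]1O | intermediate
19 | triol (C9, C11, C12 hydroxyls; ring A enone) | OC[C@]1(C)[C@@H]2[C@H]3C(=O)C=C(C)[C@@H]2[C@@]3(C)[C@H](O)C[C@H]1O | intermediate
20 | angelic acid, (Z)-2-methylbut-2-enoic acid | C/C=C(/C)C(=O)O | starting material
21 | angelic 2,4,6-trichlorobenzoic anhydride | C/C=C(/C)C(=O)OC(=O)c1c(Cl)cc(Cl)cc1Cl | intermediate (not isolated)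
22 | CNP0266467.1, the C9, C11, C12 tris-angelate of 19 | C/C=C(/C)C(=O)OC[C@]1(C)[C@@H]2[C@H]3C(=O)C=C(C)[C@@H]2[C@@]3(C)[C@H](OC(=O)/C(C)=C\C)C[C@H]1OC(=O)/C(C)=C\C | target

Total step count: 15. Longest linear sequence: 14 steps (steps 1–3 and 5–15; step 4 prepares the diene).

Least certain steps

**Step 11 (key step).** The most likely failure is dehydrogenation of the ring A silyloxycyclohexadiene: its radical cation can lose H2 and H7 and aromatise instead of being attacked at C3. A second risk is a slow or reversible 4-exo closure, which would leave time for intermolecular coupling or trapping of the C8 radical cation by nitrate. The fallback leaves the radical-cation manifold and sets out from 13. LiN(i-Pr)2 (2.2 equiv, THF, −78 °C) gives the dilithium bis(dienolate) F1. One equivalent of iodine then iodinates the less hindered C3 enolate to the lithium enolate of the C3-iodo bis-enone F2, whose C8 enolate displaces iodide in a 4-exo-tet alkylation; this is the iodine-mediated dienolate coupling known to give cyclobutanes. The route is rejoined at 15.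

**Step 5.** The most likely failure is incomplete discrimination of the two enantiotopic enone halves by a catalyst that finds two equivalent α-vinyl C–H binding sites on one carbonyl, together with a slow cycloaddition at the neopentyl β-carbon; either would erode the optical purity of 8. The ester-versus-methyl face preference is modest too, but its failure would show as a separable diastereomer. The fallback sets out from 5 and 7: the cycloaddition is run with an achiral Lewis acid (Me2AlCl, CH2Cl2, −78 °C), steps 6–11 are carried through in the racemic series, and the enantiomers of 15 are separated by chromatography on a chiral stationary phase. The route is rejoined at 15 and no new compound is made.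

**Step 6.** The most likely failures are over-reaction with the very reactive diazoethane (a second homologation, or dipolar cycloaddition to the C10=C11 enone) and loss of the silyl enol ether under Lewis acid. The fallback sets out from 8 and installs the carbon and its methyl group separately: Me3SiCHN2 with AlMe3 (CH2Cl2, −78 °C) and protodesilylation on work-up give the C8-unsubstituted ring-expanded keto ester F3. Its only enolisable position, C8, is then methylated (LiN(i-Pr)2, THF, −78 °C; MeI). The route is rejoined at 9.

**Step 12.** The most likely failure is sluggish boryl–copper addition at C11, a β-carbon next to the quaternary C1, which would let reduction or reaction at the ring A enone compete. The fallback sets out from 15: nucleophilic epoxidation (t-BuOOH, DBU, CH2Cl2) on the ring B enone, again anti to the silyloxymethyl group, gives the epoxy ketone F4. Reductive opening at C10 with PhSeNa (from (PhSe)2 and NaBH4, AcOH, EtOH, 0 °C) then gives the β-hydroxy ketone; an electron-transfer reductant is avoided because of the cyclobutane. The route is rejoined at 17.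

**Step 15.** The most likely failure is incomplete acylation of the two secondary hydroxyls, each next to a quaternary carbon, so that mono- and bis-angelates persist even with excess mixed anhydride, with Z to E isomerisation setting in when the reaction is forced. The fallback sets out from 19 and builds the angelate double bonds after acylation. Esterification with 2-[bis(2,2,2-trifluoroethoxy)phosphoryl]propanoic acid (N,N'-dicyclohexylcarbodiimide, 4-dimethylaminopyridine, CH2Cl2) has no geometry to lose and can be pushed to the tris(phosphonopropionate) F5. A Z-selective Still–Gennari olefination with acetaldehyde (KN(SiMe3)2, 18-crown-6, THF, −78 °C) then gives the three (Z)-2-methylbut-2-enoates. The route is rejoined at 22.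

Further compounds

F1 | step 11 | dilithium bis(dienolate) of 13 (C3=C4 and C8=C9 enolates) | [Li+].[Li+].CC(C)(C)[Si](c1ccccc1)(c1ccccc1)OC[C@]1(C)[C@@H]2C=C([O-])C=C(C)[C@@H]2C(C)=C([O-])C=C1
F2 | step 11 | lithium C8=C9 dienolate of the C3-iodo bis-enone | [Li+].CC(C)(C)[Si](c1ccccc1)(c1ccccc1)OC[C@]1(C)[C@@H]2C(I)C(=O)C=C(C)[C@@H]2C(C)=C([O-])C=C1
F0 | step 5 | none | none
F3 | step 6 | C8-unsubstituted ring-expanded keto ester (C8H2 between C7 and the C9 ketone) | COC(=O)[C@]1(C)[C@@H]2CC(O[Si](C(C)C)(C(C)C)C(C)C)=C[C@H](C)[C@@H]2CC(=O)C=C1
F4 | step 12 | C10,C11-epoxy ketone of 15 (epoxide oxygen syn to the C1 methyl) | CC(C)(C)[Si](c1ccccc1)(c1ccccc1)OC[C@]1(C)[C@@H]2[C@H]3C(=O)C=C(C)[C@@H]2[C@@]3(C)C(=O)[C@H]4O[C@@H]14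
F5 | step 15 | tris{2-[bis(2,2,2-trifluoroethoxy)phosphoryl]propanoate} of 19 | CC(P(=O)(OCC(F)(F)F)OCC(F)(F)F)C(=O)OC[C@]1(C)[C@@H]2[C@H]3C(=O)C=C(C)[C@@H]2[C@@]3(C)[C@H](OC(=O)C(C)P(=O)(OCC(F)(F)F)OCC(F)(F)F)C[C@H]1OC(=O)C(C)P(=O)(OCC(F)(F)F)OCC(F)(F)F
A1 | alternative 1 | cyclobutene β-keto ester: tert-butyl cyclobut-1-ene-1-carboxylate with the C9(OSi)–C10–C11(=O)–C1H(Me)CO2Me chain on C8 and the dioxolane-protected acetyl group on C7 | COC(=O)C(C)C(=O)C[C@@H](O[Si](C)(C)C(C)(C)C)[C@]1(C)[C@@H](C2(C)OCCO2)C=C1C(=O)OC(C)(C)C
A2 | alternative 1 | bridged keto diester with ring B closed across the cyclobutane | COC(=O)[C@]1(C)[C@@H]2[C@@H](C(=O)OC(C)(C)C)[C@@](C)([C@H]2C3(C)OCCO3)[C@H](O[Si](C)(C)C(C)(C)C)CC1=O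
A3 | alternative 2 | C9=C11 trimethylsilyl enol ether of the tricycle with a six-membered bridge | CC(C)(C)[Si](C)(C)OC[C@]1(C)[C@@H]2[C@H]3C(=O)C=C(C)[C@@H]2[C@@]3(C)C(O[Si](C)(C)C)=C1
A4 | alternative 2 | tricyclic bis-enone with the C9 ketone and C10=C11 (tert-butyldimethylsilyl ether) | CC(C)(C)[Si](C)(C)OC[C@]1(C)[C@@H]2[C@H]3C(=O)C=C(C)[C@@H]2[C@@]3(C)C(=O)C=C1
A5 | alternative 3 | NH-pyrrolidine triester with nitrogen between C2 and C7 | CC(C)(C)[Si](C)(C)OC[C@@](C)(C=C)[C@@H]1[C@@H](C(=O)OC)[C@](C)(C(=O)OC)[C@@H](C(=O)OC(C)(C)C)N1
A6 | alternative 3 | tetrasubstituted cyclobutane triester | CC(C)(C)[Si](C)(C)OC[C@@](C)(C=C)[C@@H]1[C@@H](C(=O)OC)[C@](C)(C(=O)OC)[C@H]1C(=O)OC(C)(C)C
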